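## Retrosynthetic overview

1. Target 19 ⇐ desilylation of bis-TIPS ether 18 ⇐ ring A ether closure (O7 onto a C9' mesylate) of triol 16 ⇐ LiBH4 opening of bicyclic lactone 15.
2. 15 ⇐ ring B ether closure (O7' onto a C9 mesylate, retention at C7') of triol lactone 13 ⇐ enolate hydroxylation at C8' of aldol adduct 11.
3. Key C7'–C8' bond: intermolecular anti-aldol of the lithium enolate of trans-lactone 10 with aldehyde 2.
4. 10 ⇐ Evans syn-aldol/lactonization of succinate imide 5 with the same aldehyde 2 (sets C7 and C8; ring A is first made as a γ-lactone).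
5. Ring order: ring A as lactone (step 3), ring B as ether (step 10), ring A re-formed as ether (step 12).

Assumption: lignan numbering is used (ring A = C7–O–C9'–C8'–C8, ring B = C7'–O–C9–C8–C8', C8' carries the tertiary OH), the target read from the SMILES is (7S,8R,7'R,8'S) with both aryl groups exo, and Ar = 3-methoxy-4-(triisopropylsilyloxy)phenyl.

## Route

Step 1
Reactants: 1 vanillin (4-hydroxy-3-methoxybenzaldehyde)
Product: 2 3-methoxy-4-(triisopropylsilyloxy)benzaldehyde (ArCHO)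
Conditions: TIPSCl, imidazole, DMF, rt
Reagents that add atoms: chlorotri(propan-2-yl)silane (TIPSCl), CC(C)[Si](Cl)(C(C)C)C(C)C
Why: Imidazole-promoted O-silylation masks the phenol as a TIPS ether that tolerates enolates, hydrides and mild acid and is removed by fluoride at the end; no stereocenter is involved.

Step 2
Reactants: 3 (4S)-4-benzyl-1,3-oxazolidin-2-one; 4 methyl 4-chloro-4-oxobutanoate
Product: 5 methyl 4-[(4S)-4-benzyl-2-oxo-1,3-oxazolidin-3-yl]-4-oxobutanoate
Conditions: n-BuLi, THF, −78 °C; then 4, −78 → 0 °C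
Reagents that add atoms: none
Why: N-acylation of the lithiated oxazolidinone (nucleophilic acyl substitution) occurs at the acid chloride, which is far more electrophilic than the methyl ester.

Step 3
Reactants: 5 methyl 4-[(4S)-4-benzyl-2-oxo-1,3-oxazolidin-3-yl]-4-oxobutanoate; 2 ArCHO
Product: 7 (4S)-4-benzyl-3-{[(2S,3S)-2-Ar-5-oxooxolan-3-yl]carbonyl}-1,3-oxazolidin-2-one (trans lactone imide), via syn-aldol hydroxy ester 6 (not isolated)
Conditions: Bu2BOTf, i-Pr2NEt, CH2Cl2, 0 °C; 2, −78 → 0 °C; pH 7 buffer, MeOH, H2O2, 0 °C; crude with pyridinium p-toluenesulfonate (cat.), CH2Cl2, rt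
Reagents that add atoms: none
Why: Evans syn-aldol through the Z-boron enolate of the imide and a Zimmerman–Traxler chair, the aldehyde adding to the enolate face opposite the benzyl group of the (S)-auxiliary, sets C7 and C8, and the syn γ-hydroxy ester lactonizes to the trans-4,5-disubstituted butyrolactone (ring A).

Step 4
Reactants: 7 trans lactone imide
Product: 8 (2S,3S)-2-Ar-5-oxooxolane-3-carboxylic acid
Conditions: LiOH, H2O2, THF/H2O (3:1), 0 °C; Na2SO3; HCl to pH 2
Reagents that add atoms: hydrogen peroxide (used as LiOOH), OO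
Why: Hydroperoxide cleavage of an Evans imide attacks the exocyclic carbonyl selectively and does not epimerize C8, and any lactone opened by base re-closes on acidification.

Step 5
Reactants: 8 (2S,3S)-2-Ar-5-oxooxolane-3-carboxylic acid
Product: 9 (4R,5S)-4-(hydroxymethyl)-5-Ar-oxolan-2-one
Conditions: BH3·SMe2, THF, 0 °C → rt; MeOH quench
Reagents that add atoms: none
Why: Borane reduces the carboxylic acid chemoselectively through its acyloxyborane and leaves the γ-lactone and the aryl silyl ether untouched.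

Step 6
Reactants: 9 (4R,5S)-4-(hydroxymethyl)-5-Ar-oxolan-2-one
Product: 10 (4R,5S)-4-[(tert-butyldimethylsilyloxy)methyl]-5-Ar-oxolan-2-one
Conditions: TBSCl, imidazole, CH2Cl2, 0 °C → rt
Reagents that add atoms: tert-butyl(chloro)dimethylsilane (TBSCl), CC(C)(C)[Si](C)(C)Cl
Why: Silylation of the primary alcohol blocks translactonization and alkoxide side reactions in the enolate steps that follow.

Step 7
Reactants: 10 (4R,5S)-4-[(tert-butyldimethylsilyloxy)methyl]-5-Ar-oxolan-2-one; 2 ArCHO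
Product: 11 (3R,4R,5S)-4-[(tert-butyldimethylsilyloxy)methyl]-3-[(S)-hydroxy(Ar)methyl]-5-Ar-oxolan-2-one (anti-aldol adduct)
Conditions: LiN(i-Pr)2, THF, −78 °C; 2, −78 °C; AcOH quench at −78 °C
Reagents that add atoms: none
Why: In this intermolecular aldol addition the aldehyde adds to the lactone lithium enolate trans to the C8 silyloxymethyl arm (sets C8'), and the ring-locked E-enolate reacts through a Zimmerman–Traxler chair to give mainly the anti carbinol (sets C7', expected anti:syn about 3–5:1), the syn epimer being removed by chromatography.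

Step 8
Reactants: 11 anti-aldol adduct
Product: 12 (3R,4R,5S)-4-[(tert-butyldimethylsilyloxy)methyl]-3-hydroxy-3-[(R)-hydroxy(Ar)methyl]-5-Ar-oxolan-2-one
Conditions: LiN(i-Pr)2 (2.4 equiv), THF, −78 → −40 °C; 3-phenyl-2-(phenylsulfonyl)oxaziridine, −78 °C; AcOH quench
Reagents that add atoms: 3-phenyl-2-(phenylsulfonyl)oxaziridine (racemic Davis reagent), O=S(=O)(c1ccccc1)N1OC1c1ccccc1
Why: Davis enolate hydroxylation of the alkoxide–enolate dianion (which can neither β-eliminate nor retro-aldolize) delivers oxygen anti to the C8 arm, so the C8' OH ends up trans to C9 and the carbinol arm cis to C9, while C7' is untouched.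

Step 9
Reactants: 12 α-hydroxy lactone
Product: 13 (3R,4R,5S)-3-hydroxy-3-[(R)-hydroxy(Ar)methyl]-4-(hydroxymethyl)-5-Ar-oxolan-2-one
Conditions: HF·pyridine, pyridine, THF, 0 °C → rt
Reagents that add atoms: none
Why: Buffered acidic fluoride cleaves the primary alkyl TBS ether much faster than the hindered aryl TIPS ethers (selective desilylation).

Step 10
Reactants: 13 triol lactone
Product: 15 (3S,3aR,6R,6aR)-3,6-di-Ar-6a-hydroxytetrahydro-1H,3H-furo[3,4-c]furan-1-one (bicyclic lactone), via primary mesylate 14 (not isolated)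
Conditions: MsCl (1.1 equiv), pyridine, −20 → 0 °C; then 50 °C
Reagents that add atoms: none
Why: Selective sulfonylation of the only primary hydroxyl followed by intramolecular Williamson-type 5-exo-tet displacement by the cis C7' hydroxyl closes ring B with retention at C7', because the C7'–O bond is never broken.

Step 11
Reactants: 15 bicyclic lactone
Product: 16 (2R,3S,4R)-2-Ar-4-[(S)-hydroxy(Ar)methyl]-3-(hydroxymethyl)oxolan-3-ol
Conditions: LiBH4, THF, 0 °C → rt; aq. NH4Cl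
Reagents that add atoms: none
Why: Hydride reduction of the lactone to the diol opens ring A at the acyl carbon only, so no stereocenter is touched and the aryl silyl ethers survive.

Step 12
Reactants: 16 triol
Product: 18 (1S,3aS,4R,6aR)-1,4-di-Ar-tetrahydro-1H,3H-furo[3,4-c]furan-3a-ol (bis-TIPS ether of the target), via primary mesylate 17 (not isolated)
Conditions: MsCl (1.1 equiv), pyridine, 0 °C → rt; then 60 °C
Reagents that add atoms: none
Why: The same mesylation/5-exo-tet etherification lets the C7 benzylic hydroxyl displace the primary C9' mesylate with retention at C7, re-closing ring A as the ether and completing the cis-fused furofuran.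

Step 13
Reactants: 18 bis-TIPS ether of the target
Product: 19 8-hydroxypinoresinol, (1S,3aS,4R,6aR)-1,4-bis(4-hydroxy-3-methoxyphenyl)tetrahydro-1H,3H-furo[3,4-c]furan-3a-ol
Conditions: Bu4NF, AcOH, THF, 0 °C
Reagents that add atoms: none
Why: Fluoride-induced cleavage of the two aryl silyl ethers under acetic acid buffering frees the phenols without ionizing the benzylic ethers or the tertiary alcohol.

## Compound list

1 | vanillin (4-hydroxy-3-methoxybenzaldehyde) | COc1cc(C=O)ccc1O | starting material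
2 | 3-methoxy-4-(triisopropylsilyloxy)benzaldehyde | COc1cc(C=O)ccc1O[Si](C(C)C)(C(C)C)C(C)C | intermediate
3 | (4S)-4-benzyl-1,3-oxazolidin-2-one | O=C1N[C@@H](Cc2ccccc2)CO1 | starting material
4 | methyl 4-chloro-4-oxobutanoate | COC(=O)CCC(Cl)=O | starting material
5 | methyl 4-[(4S)-4-benzyl-2-oxo-1,3-oxazolidin-3-yl]-4-oxobutanoate | COC(=O)CCC(=O)N1[C@@H](Cc2ccccc2)COC1=O | intermediate
6 | methyl (3S,4S)-3-{[(4S)-4-benzyl-2-oxo-1,3-oxazolidin-3-yl]carbonyl}-4-hydroxy-4-[3-methoxy-4-(triisopropylsilyloxy)phenyl]butanoate | COC(=O)C[C@H](C(=O)N1[C@@H](Cc2ccccc2)COC1=O)[C@H](O)c1ccc(O[Si](C(C)C)(C(C)C)C(C)C)c(OC)c1 | intermediate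
7 | (4S)-4-benzyl-3-{[(2S,3S)-2-[3-methoxy-4-(triisopropylsilyloxy)phenyl]-5-oxooxolan-3-yl]carbonyl}-1,3-oxazolidin-2-one | O=C1C[C@H](C(=O)N2[C@@H](Cc3ccccc3)COC2=O)[C@@H](c2ccc(O[Si](C(C)C)(C(C)C)C(C)C)c(OC)c2)O1 | intermediate
8 | (2S,3S)-2-[3-methoxy-4-(triisopropylsilyloxy)phenyl]-5-oxooxolane-3-carboxylic acid | O=C1C[C@H](C(=O)O)[C@@H](c2ccc(O[Si](C(C)C)(C(C)C)C(C)C)c(OC)c2)O1 | intermediate
9 | (4R,5S)-4-(hydroxymethyl)-5-[3-methoxy-4-(triisopropylsilyloxy)phenyl]oxolan-2-one | O=C1C[C@H](CO)[C@@H](c2ccc(O[Si](C(C)C)(C(C)C)C(C)C)c(OC)c2)O1 | intermediate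
10 | (4R,5S)-4-[(tert-butyldimethylsilyloxy)methyl]-5-[3-methoxy-4-(triisopropylsilyloxy)phenyl]oxolan-2-one | O=C1C[C@H](CO[Si](C)(C)C(C)(C)C)[C@@H](c2ccc(O[Si](C(C)C)(C(C)C)C(C)C)c(OC)c2)O1 | intermediate
11 | (3R,4R,5S)-4-[(tert-butyldimethylsilyloxy)methyl]-3-{(S)-hydroxy[3-methoxy-4-(triisopropylsilyloxy)phenyl]methyl}-5-[3-methoxy-4-(triisopropylsilyloxy)phenyl]oxolan-2-one | O=C1[C@@H]([C@H](O)c2ccc(O[Si](C(C)C)(C(C)C)C(C)C)c(OC)c2)[C@H](CO[Si](C)(C)C(C)(C)C)[C@@H](c2ccc(O[Si](C(C)C)(C(C)C)C(C)C)c(OC)c2)O1 | intermediate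
12 | (3R,4R,5S)-4-[(tert-butyldimethylsilyloxy)methyl]-3-hydroxy-3-{(R)-hydroxy[3-methoxy-4-(triisopropylsilyloxy)phenyl]methyl}-5-[3-methoxy-4-(triisopropylsilyloxy)phenyl]oxolan-2-one | O=C1[C@](O)([C@H](O)c2ccc(O[Si](C(C)C)(C(C)C)C(C)C)c(OC)c2)[C@H](CO[Si](C)(C)C(C)(C)C)[C@@H](c2ccc(O[Si](C(C)C)(C(C)C)C(C)C)c(OC)c2)O1 | intermediate
13 | (3R,4R,5S)-3-hydroxy-3-{(R)-hydroxy[3-methoxy-4-(triisopropylsilyloxy)phenyl]methyl}-4-(hydroxymethyl)-5-[3-methoxy-4-(triisopropylsilyloxy)phenyl]oxolan-2-one | O=C1[C@](O)([C@H](O)c2ccc(O[Si](C(C)C)(C(C)C)C(C)C)c(OC)c2)[C@H](CO)[C@@H](c2ccc(O[Si](C(C)C)(C(C)C)C(C)C)c(OC)c2)O1 | intermediate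
14 | primary methanesulfonate of 13 (C9 OMs) | O=C1[C@](O)([C@H](O)c2ccc(O[Si](C(C)C)(C(C)C)C(C)C)c(OC)c2)[C@H](COS(C)(=O)=O)[C@@H](c2ccc(O[Si](C(C)C)(C(C)C)C(C)C)c(OC)c2)O1 | intermediate
15 | (3S,3aR,6R,6aR)-6a-hydroxy-3,6-bis[3-methoxy-4-(triisopropylsilyloxy)phenyl]tetrahydro-1H,3H-furo[3,4-c]furan-1-one | O=C1O[C@H](c2ccc(O[Si](C(C)C)(C(C)C)C(C)C)c(OC)c2)[C@H]2CO[C@H](c3ccc(O[Si](C(C)C)(C(C)C)C(C)C)c(OC)c3)[C@@]12O | intermediate
16 | (2R,3S,4R)-4-{(S)-hydroxy[3-methoxy-4-(triisopropylsilyloxy)phenyl]methyl}-3-(hydroxymethyl)-2-[3-methoxy-4-(triisopropylsilyloxy)phenyl]oxolan-3-ol | OC[C@]1(O)[C@@H](c2ccc(O[Si](C(C)C)(C(C)C)C(C)C)c(OC)c2)OC[C@@H]1[C@H](O)c1ccc(O[Si](C(C)C)(C(C)C)C(C)C)c(OC)c1 | intermediate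
17 | primary methanesulfonate of 16 (C9' OMs) | CS(=O)(=O)OC[C@]1(O)[C@@H](c2ccc(O[Si](C(C)C)(C(C)C)C(C)C)c(OC)c2)OC[C@@H]1[C@H](O)c1ccc(O[Si](C(C)C)(C(C)C)C(C)C)c(OC)c1 | intermediate
18 | (1S,3aS,4R,6aR)-1,4-bis[3-methoxy-4-(triisopropylsilyloxy)phenyl]tetrahydro-1H,3H-furo[3,4-c]furan-3a-ol | COc1cc([C@H]2OC[C@]3(O)[C@@H](c4ccc(O[Si](C(C)C)(C(C)C)C(C)C)c(OC)c4)OC[C@H]23)ccc1O[Si](C(C)C)(C(C)C)C(C)C | intermediate
19 | 8-hydroxypinoresinol, (1S,3aS,4R,6aR)-1,4-bis(4-hydroxy-3-methoxyphenyl)tetrahydro-1H,3H-furo[3,4-c]furan-3a-ol | COc1cc([C@H]2OC[C@]3(O)[C@@H](c4ccc(O)c(OC)c4)OC[C@H]23)ccc1O | target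

## Step count and risks

Total step count: 13. Longest linear sequence: 12 steps (steps 2–13 from oxazolidinone 3, or steps 1 and 3–13 from vanillin 1).

Steps most likely to fail, in route order:

Step 7. The facial selectivity at C8' is dependable, but the anti:syn ratio at C7' from a lactone lithium enolate and an aryl aldehyde may be modest, which costs material because the SN2 ring closure of step 10 needs the anti epimer. The fallback sets out from 10 and no longer depends on the C7' configuration. The aldol is run with KN(SiMe3)2 (open transition state, syn-favouring), or the syn fraction of step 7 is used, giving the syn-aldol adduct F1. Dianion hydroxylation as in step 8 gives the C7'-epimeric diol F2, and HF·pyridine gives the C7'-epimeric triol lactone F3. Ring B is then closed by an SN1 etherification (catalytic (+)-camphor-10-sulfonic acid, CH2Cl2, 0 °C). The p-silyloxybenzyl cation is captured by the C9 hydroxyl with the aryl group exo, away from the lactone ring, so either C7' epimer converges on 15, where the fallback rejoins the route.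

Step 8. Formation of the alkoxide–enolate dianion at a hindered tertiary α-carbon may be incomplete, the lithium aldolate may retro-aldolize on warming, and the sulfonimine by-product can add to lithium enolates. The fallback sets out from 11 and oxidizes a protected mono-enolate instead. Et3SiOTf/2,6-lutidine (CH2Cl2, −78 °C) gives the C7' triethylsilyl ether F4. KN(SiMe3)2 and the same oxaziridine at −78 °C hydroxylate it anti to the C8 arm, giving the α-hydroxy lactone F5. HF·pyridine then removes the triethylsilyl and the TBS group together, so the fallback comes back at 13 and skips 12.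

Step 10. The mesylation must pick the primary hydroxyl over a benzylic and a tertiary one, and the closure runs next to a β-hydroxy lactone that tolerates neither strong base (retro-aldol) nor strong acid. The fallback sets out from 13 and closes both rings after the lactone is gone. LiBH4 (THF, 0 °C → rt) reduces 13 to the pentaol F6. MsCl (2.2 equiv) in pyridine then gives the bis-mesylate F7, which on warming closes both oxolane rings in the same flask, since each benzylic hydroxyl has only one 5-exo partner. The fallback arrives at 18 and skips 15, 16 and 17.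

Further compounds
F1 | step 7 | (3R,4R,5S)-4-[(tert-butyldimethylsilyloxy)methyl]-3-{(R)-hydroxy[3-methoxy-4-(triisopropylsilyloxy)phenyl]methyl}-5-[3-methoxy-4-(triisopropylsilyloxy)phenyl]oxolan-2-one (syn-aldol adduct) | O=C1[C@@H]([C@@H](O)c2ccc(O[Si](C(C)C)(C(C)C)C(C)C)c(OC)c2)[C@H](CO[Si](C)(C)C(C)(C)C)[C@@H](c2ccc(O[Si](C(C)C)(C(C)C)C(C)C)c(OC)c2)O1
F2 | step 7 | (3R,4R,5S)-4-[(tert-butyldimethylsilyloxy)methyl]-3-hydroxy-3-{(S)-hydroxy[3-methoxy-4-(triisopropylsilyloxy)phenyl]methyl}-5-[3-methoxy-4-(triisopropylsilyloxy)phenyl]oxolan-2-one | O=C1[C@](O)([C@@H](O)c2ccc(O[Si](C(C)C)(C(C)C)C(C)C)c(OC)c2)[C@H](CO[Si](C)(C)C(C)(C)C)[C@@H](c2ccc(O[Si](C(C)C)(C(C)C)C(C)C)c(OC)c2)O1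
F3 | step 7 | (3R,4R,5S)-3-hydroxy-3-{(S)-hydroxy[3-methoxy-4-(triisopropylsilyloxy)phenyl]methyl}-4-(hydroxymethyl)-5-[3-methoxy-4-(triisopropylsilyloxy)phenyl]oxolan-2-one | O=C1[C@](O)([C@@H](O)c2ccc(O[Si](C(C)C)(C(C)C)C(C)C)c(OC)c2)[C@H](CO)[C@@H](c2ccc(O[Si](C(C)C)(C(C)C)C(C)C)c(OC)c2)O1
F4 | step 8 | (3R,4R,5S)-4-[(tert-butyldimethylsilyloxy)methyl]-5-[3-methoxy-4-(triisopropylsilyloxy)phenyl]-3-{(S)-[3-methoxy-4-(triisopropylsilyloxy)phenyl](triethylsilyloxy)methyl}oxolan-2-one | O=C1[C@@H]([C@H](O[Si](CC)(CC)CC)c2ccc(O[Si](C(C)C)(C(C)C)C(C)C)c(OC)c2)[C@H](CO[Si](C)(C)C(C)(C)C)[C@@H](c2ccc(O[Si](C(C)C)(C(C)C)C(C)C)c(OC)c2)O1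
F5 | step 8 | (3R,4R,5S)-4-[(tert-butyldimethylsilyloxy)methyl]-3-hydroxy-5-[3-methoxy-4-(triisopropylsilyloxy)phenyl]-3-{(R)-[3-methoxy-4-(triisopropylsilyloxy)phenyl](triethylsilyloxy)methyl}oxolan-2-one | O=C1[C@](O)([C@H](O[Si](CC)(CC)CC)c2ccc(O[Si](C(C)C)(C(C)C)C(C)C)c(OC)c2)[C@H](CO[Si](C)(C)C(C)(C)C)[C@@H](c2ccc(O[Si](C(C)C)(C(C)C)C(C)C)c(OC)c2)O1
F6 | step 10 | (1R,2S,3R,4S)-2,3-bis(hydroxymethyl)-1,4-bis[3-methoxy-4-(triisopropylsilyloxy)phenyl]butane-1,2,4-triol | OC[C@](O)([C@H](O)c1ccc(O[Si](C(C)C)(C(C)C)C(C)C)c(OC)c1)[C@H](CO)[C@H](O)c1ccc(O[Si](C(C)C)(C(C)C)C(C)C)c(OC)c1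
F7 | step 10 | bis(methanesulfonate) of F6 at both primary hydroxyls | CS(=O)(=O)OC[C@](O)([C@H](O)c1ccc(O[Si](C(C)C)(C(C)C)C(C)C)c(OC)c1)[C@H](COS(C)(=O)=O)[C@H](O)c1ccc(O[Si](C(C)C)(C(C)C)C(C)C)c(OC)c1
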